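Its constants belong to no real substance; what happens was integrated by code.

I start from the amounts in this flask: more L than G is charged, and I count each species as a fraction of its charge.

    X + G → Z + G, rate k1*[X]*[G]/(1 + ([X]/Km1) + ([X]/Ksi1)^2) (Km1 = 14.1 mM, Ksi1 = 6.22 mM, k1 = 1.82 × 10⁵ L mol⁻¹ s⁻¹)
    G + L → G.L (k2 = 9.47 × 10⁶ L mol⁻¹ s⁻¹)
    2 X → X2 (k3 = 5.11 L mol⁻¹ s⁻¹)

X 10 mM; G 2.0 µM; L 2.3 µM

- the form that holds most of the catalyst when 50% of the X are converted (G / G.L)
- its share of the catalyst then

**Capture margin.** One minus the ratio of the charges gives 13.0%. I call this the capture margin, the fraction of charged L left over once each G is bound. G is therefore the limiting reagent of the capture.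

**Fraction left.** At the charge of X, one G turns over at 424 s⁻¹. Free G summed over time comes to the logarithm of the inverse margin over k2, so at this turnover I reckon the catalyst converts about 0.912% of X, hardly any. Counting dimerisation by itself, the reciprocal of the fraction left climbs by 0.102 s⁻¹ each second, going from one to two in 9.78 s. Late in the capture, free G decays at 2.84 s⁻¹, so the fraction of G left by then is <0.001%. I commit to G.L.

**Turning G.** With twice the G, the margin becomes −73.9%. The negative sign means L is used up first, leaving 42.5% of that G free. By my reckoning the fraction of X left then falls at 0.174 s⁻¹ at the charge and 0.103 s⁻¹ at half of it. The mean of these puts 50% conversion at an estimated 3.61 s, a factor of 0.369 on my dimerisation time.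

**The forecast.** It names G.L at 100%, within 99.9% to 100%: “L is in slight excess over G and binds it within about a second”.

**The result.** When 50% of the X are converted, at 9.69 s, the flask holds G.L at 100% of the catalyst, a form outside the working round. At 25.0 s, unbound L in this flask stands at 13% of its charge, and the capture margin is 13.0%. In the flask with twice the G, where the margin is −73.9%, the time to 50% conversion changes by a factor of 0.385.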